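**Plan**

- Retrosynthesis cuts, in this order: both pyran O1–C2 bonds, both C4–C4a bonds, the two C=CH2 bonds and the two aryl–CH2 bonds of the acrylate arms, and last the central diaryl ether C–O bond. Each ring B 3-OH is traced back to a formyl group.
- Enabling feature: in each half the C4 methylene lies between ring A carbon C4a and C3, and C3 also holds ring B and C2. Once C2 is an ester carbon, C3=C4 is the double bond of a 2-arylacrylate, so ring A can enter at C4 as an aryl nucleophile.
- Forward: the ring B–O–ring B ether is made first, then the two acetate arms and their methylene groups. Ring A is joined twice at C4 without ring formation, the two pyran rings close last (O1–C2), and global debenzylation ends the route.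
- Stereochemistry: both C3 centres (R) come from catalyst-controlled protonation of rhodium enolates under BINAP in the twofold arylation and are not touched afterwards.

Key step: step 11

Assumption: one enantiomer of BINAP is taken to deliver the proton to the enolate face that gives R at C3; the sense has to be assigned on the first adduct.

Remark: in the twofold reactions on the two identical halves, the half-reacted species is numbered only at step 11.

**Route**

Step 1
Reactants: 1 1-bromo-4-fluoro-2-methoxybenzene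
Product: 4 3-bromo-6-fluoro-2-methoxybenzaldehyde, via aryllithium 2 (not isolated), via lithium hemiaminal alkoxide 3 (not isolated)
Conditions: LDA, THF, −78 °C; DMF, −78 °C; aq. NH4Cl
Reagents that add atoms: N,N-dimethylformamide, CN(C)C=O
Why: Directed ortho-lithiation with a lithium amide (no bromine–lithium exchange) removes the most acidic ring proton, the one flanked by F and OMe, and the aryllithium is formylated by DMF at a temperature where it does not lose LiF.

Step 2
Reactants: 4 3-bromo-6-fluoro-2-methoxybenzaldehyde (about half of the batch)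
Product: 6 3-bromo-6-hydroxy-2-methoxybenzaldehyde, via sulfonylethyl aryl ether 5 (not isolated)
Conditions: MeSO2CH2CH2OH, NaH, DMF, 0 °C to rt; aq. HCl
Reagents that add atoms: 2-(methylsulfonyl)ethanol, CS(=O)(=O)CCO
Why: SNAr of the alkoxide at the fluoride ortho to the formyl group followed by E1cB loss of methyl vinyl sulfone is an established hydroxide-free conversion of activated aryl fluorides into phenols and avoids a Cannizzaro reaction of the aldehyde.

Step 3
Reactants: 6 3-bromo-6-hydroxy-2-methoxybenzaldehyde; 4 3-bromo-6-fluoro-2-methoxybenzaldehyde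
Product: 7 6,6'-oxybis(3-bromo-2-methoxybenzaldehyde)
Conditions: K2CO3, DMF, 110 °C
Reagents that add atoms: none
Why: SNAr diaryl ether formation between a salicylaldehyde-type phenoxide and an ortho-formyl-activated aryl fluoride, as in the known coupling of salicylaldehyde with 2-fluorobenzaldehyde; the bromides are meta to the formyl groups and stay inert.

Step 4
Reactants: 7 6,6'-oxybis(3-bromo-2-methoxybenzaldehyde)
Product: 9 6,6'-oxybis(3-bromo-2-methoxyphenol), via bis(aryl formate) 8 (not isolated)
Conditions: mCPBA, CH2Cl2, 0 °C to rt; then K2CO3, MeOH, rt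
Reagents that add atoms: meta-chloroperoxybenzoic acid, O=C(OO)c1cccc(Cl)c1
Why: Baeyer–Villiger oxidation of the two 2,6-dioxygenated benzaldehydes proceeds with migration of the electron-rich aryl group, and methanolysis of the formates turns each formyl carbon into the ring B 3-OH.

Step 5
Reactants: 9 6,6'-oxybis(3-bromo-2-methoxyphenol)
Product: 10 1,1'-oxybis[2-(benzyloxy)-4-bromo-3-methoxybenzene]
Conditions: BnBr, K2CO3, DMF, 60 °C
Reagents that add atoms: benzyl bromide, BrCc1ccccc1
Why: Williamson etherification of both phenols installs benzyl ethers that survive every later step up to the final hydrogenolysis.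

Step 6
Reactants: 10 1,1'-oxybis[2-(benzyloxy)-4-bromo-3-methoxybenzene]
Product: 11 di-tert-butyl 2,2'-[oxybis(3-(benzyloxy)-2-methoxy-4,1-phenylene)]diacetate
Conditions: BrZnCH2CO2t-Bu (stock solution in THF), Pd(dba)2, P(t-Bu)3, THF, rt to 50 °C
Reagents that add atoms: (2-tert-butoxy-2-oxoethyl)zinc bromide, CC(C)(C)OC(=O)C[Zn]Br
Why: Negishi-type α-arylation of a zinc ester enolate (Reformatsky reagent) under zerovalent palladium with a bulky trialkylphosphine needs no strong base, so both aryl bromides are replaced by CH2CO2t-Bu while the benzyl ethers and the diaryl ether are untouched.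

Step 7
Reactants: 11 di-tert-butyl 2,2'-[oxybis(3-(benzyloxy)-2-methoxy-4,1-phenylene)]diacetate
Product: 12 di-tert-butyl 2,2'-[oxybis(3-(benzyloxy)-2-methoxy-4,1-phenylene)]bis(prop-2-enoate)
Conditions: (CH2O)n, K2CO3, n-Bu4NI, toluene, 80 °C; BHT on work-up
Reagents that add atoms: formaldehyde (as paraformaldehyde), C=O
Why: α-Methylenation by aldol addition of the ester enolate to formaldehyde and E1cB dehydration under solid–liquid phase-transfer conditions is the standard entry to 2-arylacrylates from arylacetates; the product is kept cold and used at once.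

Step 8
Reactants: 13 4-bromoresorcinol
Product: 14 5-(benzyloxy)-2-bromophenol
Conditions: BnBr (1.0 equiv), K2CO3, acetone, reflux
Reagents that add atoms: benzyl bromide, BrCc1ccccc1
Why: Regioselective Williamson benzylation occurs at the unhindered hydroxyl para to bromine, since the phenoxide next to bromine is the more hindered and less nucleophilic one; dibenzylated and regioisomeric material is removed by chromatography.

Step 9
Reactants: 14 5-(benzyloxy)-2-bromophenol
Product: 15 4-(benzyloxy)-1-bromo-2-(methoxymethoxy)benzene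
Conditions: MOMCl, i-Pr2NEt, CH2Cl2, 0 °C to rt
Reagents that add atoms: chloromethyl methyl ether, COCCl
Why: Acetal protection (O-alkylation with MOMCl) masks the future O1 phenol with a group that tolerates organolithium and hydride reagents and is removable by acid without touching benzyl ethers.

Step 10
Reactants: 15 4-(benzyloxy)-1-bromo-2-(methoxymethoxy)benzene
Product: 18 [4-(benzyloxy)-2-(methoxymethoxy)phenyl]boronic acid, via aryllithium 16 (not isolated), via lithium triisopropoxyborate 17 (not isolated)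
Conditions: n-BuLi, THF, −78 °C; B(Oi-Pr)3, −78 °C to rt; aq. NH4Cl
Reagents that add atoms: triisopropyl borate, CC(C)OB(OC(C)C)OC(C)C; water, O
Why: Bromine–lithium exchange is faster than any deprotonation at −78 °C, and borylation of the aryllithium followed by mild hydrolysis gives the boronic acid with the MOM ether intact.

Step 11
Reactants: 12 di-tert-butyl 2,2'-[oxybis(3-(benzyloxy)-2-methoxy-4,1-phenylene)]bis(prop-2-enoate); 18 [4-(benzyloxy)-2-(methoxymethoxy)phenyl]boronic acid (5 equiv in portions)
Product: 20 di-tert-butyl (2R,2'R)-2,2'-[oxybis(3-(benzyloxy)-2-methoxy-4,1-phenylene)]bis{3-[4-(benzyloxy)-2-(methoxymethoxy)phenyl]propanoate}, via mono-adduct 19 (not isolated)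
Conditions: Rh(acac)(C2H4)2 (6 mol %), BINAP (6.6 mol %) of the handedness that delivers (R,R)-20, B(OH)3, 1,4-dioxane, 70 °C
Reagents that add atoms: none
Why: Transmetallation of 18 to monovalent rhodium gives an aryl–rhodium species that inserts the 1,1-disubstituted acrylate with the aryl group on the CH2 terminus (C4–C4a bond), and the resulting oxa-π-allyl rhodium enolate is protonated at C3 by boric acid inside the bisphosphine pocket, which frees the catalyst for the next turnover. The closest known reaction type is the rhodium-catalysed conjugate addition of arylboronic acids to α-substituted tert-butyl acrylates with enantioselective protonation. No ring closes; the two additions take place at remote, independent acrylate arms by way of mono-adduct 19. Each new C3 stereocentre is set by the catalyst alone, the face of C-protonation being dictated by the BINAP enantiomer, so the second event should not feel the first, the R,R isomer should dominate, and the minor meso isomer is a separable diastereomer. The step needs addition at the terminal carbon only, which the unsubstituted CH2 of the acrylate secures, and configurational stability of the new α-aryl ester, which the bulky tert-butyl ester, the weak proton source and the absence of added base should secure.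

Step 12
Reactants: 20 di-tert-butyl (2R,2'R)-2,2'-[oxybis(3-(benzyloxy)-2-methoxy-4,1-phenylene)]bis{3-[4-(benzyloxy)-2-(methoxymethoxy)phenyl]propanoate}
Product: 21 (2R,2'R)-2,2'-[oxybis(3-(benzyloxy)-2-methoxy-4,1-phenylene)]bis{3-[4-(benzyloxy)-2-(methoxymethoxy)phenyl]propan-1-ol}
Conditions: LiAlH4, THF, 0 °C; H2O, aq. NaOH
Reagents that add atoms: none
Why: LiAlH4 reduction of both esters to primary alcohols is run cold so that hydride delivery outpaces enolisation of the α-aryl ester, which keeps C3 intact and turns the ester carbon into C2.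

Step 13
Reactants: 21 (2R,2'R)-2,2'-[oxybis(3-(benzyloxy)-2-methoxy-4,1-phenylene)]bis{3-[4-(benzyloxy)-2-(methoxymethoxy)phenyl]propan-1-ol}
Product: 22 (2R,2'R)-2,2'-[oxybis(3-(benzyloxy)-2-methoxy-4,1-phenylene)]bis{3-[4-(benzyloxy)-2-hydroxyphenyl]propan-1-ol}
Conditions: HCl (cat.), MeOH, 45 °C
Reagents that add atoms: none
Why: Acid-catalysed transacetalisation of the two aryl MOM ethers to methanol frees the ring A phenols ortho to the C4 methylene while the benzyl ethers, the primary alcohols and the C3 centres are unaffected.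

Step 14
Reactants: 22 (2R,2'R)-2,2'-[oxybis(3-(benzyloxy)-2-methoxy-4,1-phenylene)]bis{3-[4-(benzyloxy)-2-hydroxyphenyl]propan-1-ol}
Product: 23 (3R,3'R)-3,3'-[oxybis(3-(benzyloxy)-2-methoxy-4,1-phenylene)]bis[7-(benzyloxy)chromane]
Conditions: PPh3, DIAD, THF, 0 °C to rt
Reagents that add atoms: none
Why: In a twofold intramolecular Mitsunobu etherification each phenol displaces the phosphonium-activated primary C2–OH in a 6-exo-tet closure to a chroman ring, the C3 centre next to the reacting carbon being a spectator.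

Step 15
Reactants: 23 (3R,3'R)-3,3'-[oxybis(3-(benzyloxy)-2-methoxy-4,1-phenylene)]bis[7-(benzyloxy)chromane]
Product: 24 (3R,3'R)-3,3'-[oxybis(3-hydroxy-2-methoxy-4,1-phenylene)]bis(chroman-7-ol)
Conditions: H2 (1 atm), Pd/C, THF/MeOH, rt
Reagents that add atoms: none
Why: Hydrogenolysis of the four aryl benzyl ethers over palladium on carbon leaves the diaryl ether, the chroman C–O bonds and the C3 centres intact and gives the target.

**Compound list**

1 | 1-bromo-4-fluoro-2-methoxybenzene | COc1cc(F)ccc1Br | starting material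
2 | (3-bromo-6-fluoro-2-methoxyphenyl)lithium | COc1c([Li])c(F)ccc1Br | intermediate
3 | lithium (3-bromo-6-fluoro-2-methoxyphenyl)(dimethylamino)methanolate (racemic) | COc1c(C([O-])N(C)C)c(F)ccc1Br.[Li+] | intermediate
4 | 3-bromo-6-fluoro-2-methoxybenzaldehyde | COc1c(C=O)c(F)ccc1Br | intermediate
5 | 3-bromo-2-methoxy-6-[2-(methylsulfonyl)ethoxy]benzaldehyde | COc1c(C=O)c(OCCS(C)(=O)=O)ccc1Br | intermediate
6 | 3-bromo-6-hydroxy-2-methoxybenzaldehyde | COc1c(C=O)c(O)ccc1Br | intermediate
7 | 6,6'-oxybis(3-bromo-2-methoxybenzaldehyde) | COc1c(C=O)c(Oc2ccc(Br)c(OC)c2C=O)ccc1Br | intermediate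
8 | 6,6'-oxybis(3-bromo-2-methoxyphenyl) diformate | COc1c(OC=O)c(Oc2ccc(Br)c(OC)c2OC=O)ccc1Br | intermediate
9 | 6,6'-oxybis(3-bromo-2-methoxyphenol) | COc1c(O)c(Oc2ccc(Br)c(OC)c2O)ccc1Br | intermediate
10 | 1,1'-oxybis[2-(benzyloxy)-4-bromo-3-methoxybenzene] | COc1c(Br)ccc(Oc2ccc(Br)c(OC)c2OCc2ccccc2)c1OCc1ccccc1 | intermediate
11 | di-tert-butyl 2,2'-[oxybis(3-(benzyloxy)-2-methoxy-4,1-phenylene)]diacetate | COc1c(CC(=O)OC(C)(C)C)ccc(Oc2ccc(CC(=O)OC(C)(C)C)c(OC)c2OCc2ccccc2)c1OCc1ccccc1 | intermediate
12 | di-tert-butyl 2,2'-[oxybis(3-(benzyloxy)-2-methoxy-4,1-phenylene)]bis(prop-2-enoate) | COc1c(C(=C)C(=O)OC(C)(C)C)ccc(Oc2ccc(C(=C)C(=O)OC(C)(C)C)c(OC)c2OCc2ccccc2)c1OCc1ccccc1 | intermediate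
13 | 4-bromoresorcinol | Oc1ccc(Br)c(O)c1 | starting material
14 | 5-(benzyloxy)-2-bromophenol | Oc1cc(OCc2ccccc2)ccc1Br | intermediate
15 | 4-(benzyloxy)-1-bromo-2-(methoxymethoxy)benzene | COCOc1cc(OCc2ccccc2)ccc1Br | intermediate
16 | [4-(benzyloxy)-2-(methoxymethoxy)phenyl]lithium | COCOc1cc(OCc2ccccc2)ccc1[Li] | intermediate
17 | lithium [4-(benzyloxy)-2-(methoxymethoxy)phenyl]triisopropoxyborate | [Li+].COCOc1cc(OCc2ccccc2)ccc1[B-](OC(C)C)(OC(C)C)OC(C)C | intermediate
18 | [4-(benzyloxy)-2-(methoxymethoxy)phenyl]boronic acid | OB(O)c1ccc(OCc2ccccc2)cc1OCOC | intermediate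
19 | mono-adduct: one arm (R)-configured tert-butyl 2-aryl-3-[4-(benzyloxy)-2-(methoxymethoxy)phenyl]propanoate, other arm still tert-butyl 2-arylacrylate | COc1c([C@@H](Cc2ccc(OCc3ccccc3)cc2OCOC)C(=O)OC(C)(C)C)ccc(Oc2ccc(C(=C)C(=O)OC(C)(C)C)c(OC)c2OCc2ccccc2)c1OCc1ccccc1 | intermediate
20 | di-tert-butyl (2R,2'R)-2,2'-[oxybis(3-(benzyloxy)-2-methoxy-4,1-phenylene)]bis{3-[4-(benzyloxy)-2-(methoxymethoxy)phenyl]propanoate} | COc1c([C@@H](Cc2ccc(OCc3ccccc3)cc2OCOC)C(=O)OC(C)(C)C)ccc(Oc2ccc([C@@H](Cc3ccc(OCc4ccccc4)cc3OCOC)C(=O)OC(C)(C)C)c(OC)c2OCc2ccccc2)c1OCc1ccccc1 | intermediate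
21 | (2R,2'R)-2,2'-[oxybis(3-(benzyloxy)-2-methoxy-4,1-phenylene)]bis{3-[4-(benzyloxy)-2-(methoxymethoxy)phenyl]propan-1-ol} | COc1c([C@@H](Cc2ccc(OCc3ccccc3)cc2OCOC)CO)ccc(Oc2ccc([C@@H](Cc3ccc(OCc4ccccc4)cc3OCOC)CO)c(OC)c2OCc2ccccc2)c1OCc1ccccc1 | intermediate
22 | (2R,2'R)-2,2'-[oxybis(3-(benzyloxy)-2-methoxy-4,1-phenylene)]bis{3-[4-(benzyloxy)-2-hydroxyphenyl]propan-1-ol} | COc1c([C@@H](Cc2ccc(OCc3ccccc3)cc2O)CO)ccc(Oc2ccc([C@@H](Cc3ccc(OCc4ccccc4)cc3O)CO)c(OC)c2OCc2ccccc2)c1OCc1ccccc1 | intermediate
23 | (3R,3'R)-3,3'-[oxybis(3-(benzyloxy)-2-methoxy-4,1-phenylene)]bis[7-(benzyloxy)chromane] | COc1c([C@@H]2COc3cc(OCc4ccccc4)ccc3C2)ccc(Oc2ccc([C@@H]3COc4cc(OCc5ccccc5)ccc4C3)c(OC)c2OCc2ccccc2)c1OCc1ccccc1 | intermediate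
24 | (3R,3'R)-3,3'-[oxybis(3-hydroxy-2-methoxy-4,1-phenylene)]bis(chroman-7-ol) | COc1c([C@@H]2COc3cc(O)ccc3C2)ccc(Oc2ccc([C@@H]3COc4cc(O)ccc4C3)c(OC)c2O)c1O | target

**Count**

Total steps: 15. Longest linear sequence: 12 steps (steps 1–7 and 11–15, from compound 1); the ring A boronic acid takes 3 steps (8–10).

**Steps most likely to fail**

1. Step 11. What may go wrong: poor facial selectivity in the protonation of an α-aryl rhodium enolate, epimerisation at C3 after protonation, or protodeboronation of the electron-rich ortho-alkoxy boronic acid that starves the second addition.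
Fallback: auxiliary-controlled enolate alkylation, setting out from 11 and coming back at 21. Cleavage of both tert-butyl esters of 11 (TFA, Et3SiH, CH2Cl2, 0 °C) should give 2,2'-[oxybis(3-(benzyloxy)-2-methoxy-4,1-phenylene)]diacetic acid F1. Activation as the mixed pivalic anhydride (PivCl, Et3N, THF, −20 °C) and acylation of lithiated (R)-4-benzyl-2-oxazolidinone gives the bis(N-arylacetyl oxazolidinone) F2. The ring A electrophile is made from aryllithium 16 (generated from 15 as in step 10): DMF quench gives 4-(benzyloxy)-2-(methoxymethoxy)benzaldehyde F3, NaBH4 in MeOH gives [4-(benzyloxy)-2-(methoxymethoxy)phenyl]methanol F4, and Appel bromination (CBr4, PPh3, CH2Cl2, 0 °C) gives 4-(benzyloxy)-1-(bromomethyl)-2-(methoxymethoxy)benzene F5, which is used at once. Twofold enolisation of F2 (NaHMDS, THF, −78 °C) and alkylation with F5 on the enolate face away from the auxiliary benzyl group should give the (R,R)-dialkylated bis(imide) F6. Reductive removal of both auxiliaries (LiBH4, H2O, Et2O/THF, 0 °C) then leads directly to diol 21, and the route goes on with step 13.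

2. Step 7. What may go wrong: Michael addition of unreacted ester enolate to the acrylate already formed, and base-induced oligomerisation of the 2-arylacrylate arms.
Fallback: Mannich reaction and elimination, setting out from 11 and coming back at 12. Twofold enolisation of 11 (LiHMDS, THF, −78 °C) and trapping with dimethylmethyleneammonium iodide gives the bis(β-dimethylamino ester) F7. Quaternisation with MeI gives the bis(trimethylammonium iodide) F8, and mild base (aq. NaHCO3, CH2Cl2) induces E1cB loss of trimethylamine to give bis(acrylate) 12 at room temperature, with no free enolate present beside the product.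

3. Step 6. What may go wrong: slow oxidative addition into the electron-rich ortho-alkoxy C–Br bonds, so that the reaction stalls after one coupling or ends in protodebromination.
Fallback: organolithium acylation and Wittig methylenation, setting out from 10 and coming back at 12 (compound 11 is bypassed). Twofold bromine–lithium exchange of 10 (n-BuLi, THF, −78 °C) gives the dilithio diaryl ether F9, which is added to excess di-tert-butyl oxalate at −78 °C to give the bis(tert-butyl arylglyoxylate) F10. Wittig methylenation of both keto groups (Ph3PCH3Br, KOt-Bu, THF, 0 °C) gives bis(acrylate) 12.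

**Further compounds**

F1 | step 11 | 2,2'-[oxybis(3-(benzyloxy)-2-methoxy-4,1-phenylene)]diacetic acid | COc1c(CC(=O)O)ccc(Oc2ccc(CC(=O)O)c(OC)c2OCc2ccccc2)c1OCc1ccccc1
F2 | step 11 | bis{N-arylacetyl (R)-4-benzyl-2-oxazolidinone} of F1 | COc1c(CC(=O)N2[C@H](Cc3ccccc3)COC2=O)ccc(Oc2ccc(CC(=O)N3[C@H](Cc4ccccc4)COC3=O)c(OC)c2OCc2ccccc2)c1OCc1ccccc1
F3 | step 11 | 4-(benzyloxy)-2-(methoxymethoxy)benzaldehyde | COCOc1cc(OCc2ccccc2)ccc1C=O
F4 | step 11 | [4-(benzyloxy)-2-(methoxymethoxy)phenyl]methanol | COCOc1cc(OCc2ccccc2)ccc1CO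
F5 | step 11 | 4-(benzyloxy)-1-(bromomethyl)-2-(methoxymethoxy)benzene | COCOc1cc(OCc2ccccc2)ccc1CBr
F6 | step 11 | (R,R)-dialkylated bis{N-acyl (R)-4-benzyl-2-oxazolidinone} | COc1c([C@@H](Cc2ccc(OCc3ccccc3)cc2OCOC)C(=O)N2[C@H](Cc3ccccc3)COC2=O)ccc(Oc2ccc([C@@H](Cc3ccc(OCc4ccccc4)cc3OCOC)C(=O)N3[C@H](Cc4ccccc4)COC3=O)c(OC)c2OCc2ccccc2)c1OCc1ccccc1
F7 | step 7 | di-tert-butyl 2,2'-[oxybis(3-(benzyloxy)-2-methoxy-4,1-phenylene)]bis[3-(dimethylamino)propanoate] (stereoisomer mixture) | COc1c(C(CN(C)C)C(=O)OC(C)(C)C)ccc(Oc2ccc(C(CN(C)C)C(=O)OC(C)(C)C)c(OC)c2OCc2ccccc2)c1OCc1ccccc1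
F8 | step 7 | bis(trimethylammonium iodide) of F7 (stereoisomer mixture) | COc1c(C(C[N+](C)(C)C)C(=O)OC(C)(C)C)ccc(Oc2ccc(C(C[N+](C)(C)C)C(=O)OC(C)(C)C)c(OC)c2OCc2ccccc2)c1OCc1ccccc1.[I-].[I-]
F9 | step 6 | dilithio species: 1,1'-oxybis[2-(benzyloxy)-4-lithio-3-methoxybenzene] | COc1c([Li])ccc(Oc2ccc([Li])c(OC)c2OCc2ccccc2)c1OCc1ccccc1
F10 | step 6 | di-tert-butyl 2,2'-[oxybis(3-(benzyloxy)-2-methoxy-4,1-phenylene)]bis(2-oxoacetate) | COc1c(C(=O)C(=O)OC(C)(C)C)ccc(Oc2ccc(C(=O)C(=O)OC(C)(C)C)c(OC)c2OCc2ccccc2)c1OCc1ccccc1
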